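**Retrosynthetic overview**

1. The C8 formyl group goes in last, by ortho-formylation of the 7-hydroxy homoisoflavone (C8 is the only free position of ring A, the benzo ring).
2. Key disconnection C3–C4: the formyl carbon of an O-propargylated salicylaldehyde becomes an acyl anion equivalent (Breslow intermediate of an N-heterocyclic carbene) and adds to the unactivated aryl alkyne. This closes the pyranone ring, the only ring that is built.
3. The exocyclic alkene formed is moved into the ring (benzylidenechromanone to 3-benzylchromone) and the MOM group is removed in the same flask.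
4. The aryl alkyne comes from a Sonogashira coupling of the terminal propargyl ether with 4-iodoanisole (ring B, the anisyl ring, is bought).
5. Ring A is bought as 2,4,6-trihydroxy-3-methylbenzaldehyde; its OH groups are etherified in order of reactivity: para OH (MOM), unhindered ortho OH (propargyl), chelated ortho OH beside the methyl (methyl).

Assumption: the target has no stereocentre and no stereogenic double bond, so the achiral compound as drawn is made; 2,4,6-trihydroxy-3-methylbenzaldehyde is taken as a catalogue compound (otherwise one Vilsmeier formylation from 2-methylphloroglucinol).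

**Route**

Step 1
Reactants: 1 2,4,6-trihydroxy-3-methylbenzaldehyde; 2 chloromethyl methyl ether (MOMCl)
Product: 3 2,6-dihydroxy-4-(methoxymethoxy)-3-methylbenzaldehyde
Conditions: MOMCl (1.05 equiv), i-Pr2NEt (1.2 equiv), THF, 0 °C
Reagents that add atoms: chloromethyl methyl ether, COCCl
Why: The 4-OH is para to the formyl group, not hydrogen-bonded and the most acidic, so with an amine base and one equivalent of MOMCl it is etherified first (Williamson-type acetal ether formation); no stereocentre is formed.

Step 2
Reactants: 3 2,6-dihydroxy-4-(methoxymethoxy)-3-methylbenzaldehyde; 4 propargyl bromide; 5 iodomethane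
Product: 7 2-methoxy-4-(methoxymethoxy)-3-methyl-6-(prop-2-yn-1-yloxy)benzaldehyde, via mono-propargyl ether 6 (not isolated)
Conditions: K2CO3 (3 equiv), propargyl bromide (1.05 equiv), DMF, rt; then MeI (3 equiv), 45 °C
Reagents that add atoms: propargyl bromide, C#CCBr; iodomethane, CI
Why: The C6-OH (next to H) is less hindered and less strongly chelated than the C2-OH buttressed by the methyl group, so one equivalent of propargyl bromide reacts there first and excess MeI with warming then methylates the chelated C2-OH (two sequential Williamson ether syntheses).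

Step 3
Reactants: 7 2-methoxy-4-(methoxymethoxy)-3-methyl-6-(prop-2-yn-1-yloxy)benzaldehyde; 8 4-iodoanisole
Product: 9 2-methoxy-4-(methoxymethoxy)-6-{[3-(4-methoxyphenyl)prop-2-yn-1-yl]oxy}-3-methylbenzaldehyde
Conditions: 4-iodoanisole (1.1 equiv), PdCl2(PPh3)2 (2 mol%), CuI (4 mol%), Et3N, THF, rt
Reagents that add atoms: 4-iodoanisole, COc1ccc(I)cc1
Why: Sonogashira coupling (zerovalent palladium formed in situ from the divalent precatalyst, copper acetylide transmetalation) arylates the terminal alkyne at room temperature, where the aldehyde, the MOM ether and the propargylic C–O bond are left alone.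

Step 4
Reactants: 9 2-methoxy-4-(methoxymethoxy)-6-{[3-(4-methoxyphenyl)prop-2-yn-1-yl]oxy}-3-methylbenzaldehyde
Product: 12 7-hydroxy-5-methoxy-3-(4-methoxybenzyl)-6-methyl-4H-chromen-4-one, via (E)-benzylidenechromanone MOM ether 10 (not isolated), via 7-O-MOM chromone 11 (not isolated)
Conditions: 3-mesityl-5,6,7,8-tetrahydro-4H-cyclohepta[d]thiazol-3-ium perchlorate (10 mol%), K2CO3 (20 mol%), THF, 70 °C; then AcOH (0.5 equiv), EtOH, RhCl3·3H2O (5 mol%), 80 °C; then 3 M aq. HCl, 60 °C
Reagents that add atoms: none
Why: The thiazol-2-ylidene converts the formyl carbon into a nucleophilic Breslow intermediate (acyl anion equivalent) that adds to the unactivated alkyne in a concerted 6-exo, Conia-ene-type syn hydroacylation (NHC-catalysed intramolecular alkyne hydroacylation), forming C3–C4 and the E alkene; after the carbene is quenched with AcOH, a rhodium hydride from RhCl3·3H2O in ethanol shifts the exocyclic C=C into the ring (known benzylidenechromanone to 3-benzylchromone isomerisation, driven by 4-pyranone formation) and aqueous HCl hydrolyses the MOM acetal.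

Step 5
Reactants: 12 7-hydroxy-5-methoxy-3-(4-methoxybenzyl)-6-methyl-4H-chromen-4-one; 13 hexamethylenetetramine
Product: 14 7-hydroxy-5-methoxy-3-(4-methoxybenzyl)-6-methyl-4-oxo-4H-chromene-8-carbaldehyde
Conditions: HMTA (3 equiv), TFA, 80 °C; then 3 M aq. HCl, 60 °C
Reagents that add atoms: hexamethylenetetramine, C1N2CN3CN1CN(C2)C3; water, O
Why: Duff formylation: the iminium from protonated HMTA attacks C8, the only free position of ring A and ortho to the free 7-OH, and internal hydride transfer followed by hydrolysis of the benzylic iminium gives the aldehyde, while the chromone and the aryl methyl ethers are acid-stable and the less activated ring B should not compete.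

**Compound list**

1 | 2,4,6-trihydroxy-3-methylbenzaldehyde | Cc1c(O)cc(O)c(C=O)c1O | starting material
2 | chloromethyl methyl ether | COCCl | starting material
3 | 2,6-dihydroxy-4-(methoxymethoxy)-3-methylbenzaldehyde | COCOc1cc(O)c(C=O)c(O)c1C | intermediate
4 | propargyl bromide (3-bromoprop-1-yne) | C#CCBr | starting material
5 | iodomethane | CI | starting material
6 | 2-hydroxy-4-(methoxymethoxy)-3-methyl-6-(prop-2-yn-1-yloxy)benzaldehyde | COCOc1cc(OCC#C)c(C=O)c(O)c1C | intermediate
7 | 2-methoxy-4-(methoxymethoxy)-3-methyl-6-(prop-2-yn-1-yloxy)benzaldehyde | COCOc1cc(OCC#C)c(C=O)c(OC)c1C | intermediate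
8 | 4-iodoanisole | COc1ccc(I)cc1 | starting material
9 | 2-methoxy-4-(methoxymethoxy)-6-{[3-(4-methoxyphenyl)prop-2-yn-1-yl]oxy}-3-methylbenzaldehyde | COCOc1cc(OCC#Cc2ccc(OC)cc2)c(C=O)c(OC)c1C | intermediate
10 | (E)-5-methoxy-3-(4-methoxybenzylidene)-7-(methoxymethoxy)-6-methylchroman-4-one | COCOc1cc2OC/C(=C\c3ccc(OC)cc3)C(=O)c2c(OC)c1C | intermediate
11 | 5-methoxy-3-(4-methoxybenzyl)-7-(methoxymethoxy)-6-methyl-4H-chromen-4-one | COCOc1cc2occ(Cc3ccc(OC)cc3)c(=O)c2c(OC)c1C | intermediate
12 | 7-hydroxy-5-methoxy-3-(4-methoxybenzyl)-6-methyl-4H-chromen-4-one | COc1ccc(Cc2coc3cc(O)c(C)c(OC)c3c2=O)cc1 | intermediate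
13 | hexamethylenetetramine | C1N2CN3CN1CN(C2)C3 | starting material
14 | 7-hydroxy-5-methoxy-3-(4-methoxybenzyl)-6-methyl-4-oxo-4H-chromene-8-carbaldehyde | COc1ccc(Cc2coc3c(C=O)c(O)c(C)c(OC)c3c2=O)cc1 | target

**Step count**

Total steps: 5. Longest linear sequence: 5 (fully linear from 1; compounds 2, 4, 5, 8 and 13 are bought).

**Steps most likely to fail, with fallbacks**

Step 4. The aldehyde of 9 is electron-rich and flanked by two ortho oxygens, so carbene addition and the hydroacylation may be slow, and three operations are run in one flask. The fallback sets out from 9 and comes back at 11. It makes the same C3–C4 bond by reductive carbonyl umpolung instead of carbene catalysis. SmI2 (divalent samarium, 2.5 equiv) with HMPA and t-BuOH in THF at −78 to 0 °C turns the aldehyde into a ketyl radical anion, which cyclises 6-exo onto the aryl alkyne. After a second electron transfer and protonation this gives the allylic alcohol 5-methoxy-3-(4-methoxybenzylidene)-7-(methoxymethoxy)-6-methylchroman-4-ol F1 (racemic, mixture of alkene isomers). MnO2 in CH2Cl2 oxidises F1 to the enone, obtained as 10 together with its alkene isomer (Z)-5-methoxy-3-(4-methoxybenzylidene)-7-(methoxymethoxy)-6-methylchroman-4-one F2. Both isomers are converted by the RhCl3·3H2O stage of step 4 into chromone 11, where the route is rejoined.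

Step 2. The order in which the two ortho hydroxyls react decides the whole substitution pattern, and the same doubt applies to the mono-protection in step 1. The fallback sets out from 1 and comes back at 7. It replaces kinetic differentiation by full protection and carbonyl-directed unmasking. MOMCl (2.3 equiv) with i-Pr2NEt converts 1 into 2-hydroxy-4,6-bis(methoxymethoxy)-3-methylbenzaldehyde F3, in which only the buttressed, chelated OH stays free. MeI and K2CO3 in DMF give 2-methoxy-4,6-bis(methoxymethoxy)-3-methylbenzaldehyde F4. Catalytic I2 in MeOH at room temperature removes only the MOM group ortho to the formyl group and gives 6-hydroxy-2-methoxy-4-(methoxymethoxy)-3-methylbenzaldehyde F5. Propargyl bromide and K2CO3 in DMF then give 7.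

Step 5. Duff formylations of chromone phenols often give modest yields, and ring B could be formylated in TFA. The fallback sets out from 12 and comes back at 14. It fixes the C8 carbon first and oxidises afterwards. A Mannich reaction of 12 with bis(dimethylamino)methane in dioxane at 90 °C gives 8-[(dimethylamino)methyl]-7-hydroxy-5-methoxy-3-(4-methoxybenzyl)-6-methyl-4H-chromen-4-one F6, since C8 is the only position ortho to the phenol. Heating F6 with HMTA in AcOH at 100 °C and then with aqueous HCl (Sommelet-type oxidation of the benzylic amine) gives 14.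

**Further compounds**

F1 | step 4 | 5-methoxy-3-(4-methoxybenzylidene)-7-(methoxymethoxy)-6-methylchroman-4-ol (racemic, E/Z mixture, so no descriptors) | COCOc1cc2OCC(=Cc3ccc(OC)cc3)C(O)c2c(OC)c1C
F2 | step 4 | (Z)-5-methoxy-3-(4-methoxybenzylidene)-7-(methoxymethoxy)-6-methylchroman-4-one | COCOc1cc2OC/C(=C/c3ccc(OC)cc3)C(=O)c2c(OC)c1C
F3 | step 2 | 2-hydroxy-4,6-bis(methoxymethoxy)-3-methylbenzaldehyde | COCOc1cc(OCOC)c(C=O)c(O)c1C
F4 | step 2 | 2-methoxy-4,6-bis(methoxymethoxy)-3-methylbenzaldehyde | COCOc1cc(OCOC)c(C=O)c(OC)c1C
F5 | step 2 | 6-hydroxy-2-methoxy-4-(methoxymethoxy)-3-methylbenzaldehyde | COCOc1cc(O)c(C=O)c(OC)c1C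
F6 | step 5 | 8-[(dimethylamino)methyl]-7-hydroxy-5-methoxy-3-(4-methoxybenzyl)-6-methyl-4H-chromen-4-one | COc1ccc(Cc2coc3c(CN(C)C)c(O)c(C)c(OC)c3c2=O)cc1
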